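**Slowing amounts.** The change in amounts slowed in the earlier runs while both reagents remained. At 3.00 h, Thursday's flask held 34.0% target beside 66.0% of its starting material.

common to all: free catalyst 0.17 mM

| charge | starting material | partner | remark | time |
|---|---|---|---|---|
| Monday's | 0.29 M | 0.348 M | run made earlier |  |
| Friday's | 0.29 M | 0.17 M | run made earlier |  |
| Thursday's | 0.29 M | 0.26 M | run made earlier |  |
| north | 0.29 M | 0.348 M | everything together in a closed stirred flask, run for 4.0 h | 4.0 h |
| south | 0.29 M | 0.348 M (fed, over 4.00 h) | a stirred flask in which partner is dosed at a steady rate over 4.00 h without added volume, worked up at 4.0 h | 4.0 h |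
| west | 0.29 M | 0.348 M | one stirred flow tank at steady state, fed with the mixture as stated, mean residence time 4.0 h |  |
| south-east | 0.29 M (fed, over 4.00 h) | 0.348 M | a stirred flask in which starting material is dosed at a steady rate over 4.00 h without added volume, worked up at 4.0 h | 4.0 h |

| run | time / h | target / % | starting material / % |
|---|---|---|---|
| Monday's | 0.133 | 6.9 | 93.5 |
| Monday's | 0.333 | 13.7 | 85.9 |
| Monday's | 0.667 | 22.5 | 77.0 |
| Monday's | 1.00 | 28.7 | 71.4 |
| Monday's | 1.33 | 33.0 | 67.5 |
| Monday's | 2.00 | 38.4 | 61.0 |
| Monday's | 2.50 | 40.1 | 59.6 |
| Friday's | 0.500 | 9.6 | 90.6 |
| Friday's | 1.00 | 14.9 | 84.0 |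
| Friday's | 1.33 | 17.8 | 81.6 |
| Friday's | 2.00 | 20.8 | 78.7 |
| Friday's | 2.50 | 22.2 | 77.9 |
| Friday's | 3.00 | 24.0 | 76.6 |
| Thursday's | 0.500 | 14.6 | 85.9 |
| Thursday's | 1.00 | 22.0 | 77.8 |
| Thursday's | 1.33 | 26.3 | 73.9 |
| Thursday's | 2.00 | 30.9 | 68.8 |
| Thursday's | 2.50 | 32.6 | 67.2 |
| Thursday's | 3.00 | 34.0 | 66.0 |

(scatter of a reading: 0.5 percentage points)

1. the set-up with the highest amount of target at the outlet or at the end, in percent of the starting material put in ("none" if the first two lie within 2 percentage points) (north / south / west / south-east / none)
2. amount of target at the outlet or at the end, in percent of the starting material put in, north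
3. amount of target at the outlet or at the end, in percent of the starting material put in, south
4. amount of target at the outlet or at the end, in percent of the starting material put in, west
5. amount of target at the outlet or at the end, in percent of the starting material put in, south-east

- the stated concentrations are those of everything mixed, before any reaction; amounts are the same in each set-up
- the feed brings no volume worth counting
- the earlier runs were made in a closed, stirred flask

**One ratio.** At each run's last reading I divided c(target) by c(starting material) times c(partner). Thursday's run gave 3.19 M⁻¹, Friday's 3.12 M⁻¹, and Monday's, read earlier, 2.90 M⁻¹. Yet Monday's partner charge was twice Friday's. I called Thursday's reading the stall quotient, the usual reaction quotient taken where a run slows. I read the slowing as a balance. The amounts were still creeping, so I took the quotient as a floor.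

**The opposite outcome.** For north to lose its place, a rival had to come within 2 percentage points of it. The stall quotient put north at 41.9% or a little above, and Monday's run already showed 40.1% at 2.50 h. But the dosed flasks reach their whole charge at 4.00 h, and Thursday's run, with 0.26 M partner from the start, showed 34.0% at 3.00 h. So I expected north to stay first.

**The forecast.** It also named north, with 44% for north, 17.5% for south, 31% for west and 17.2% for south-east. Its ground was this: “This points to catalyst dying with time, not equilibrium or product inhibition”. There we differed.

**The result.** The flask that came first was north, with 43.2%. South gave 34.0% against the forecast's 17.5%, south-east 34.3% and west 34.7%.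

    starting material + partner + free catalyst ⇌ target + free catalyst, rate k1*[starting material]*[partner]*[free catalyst] forward; the back reaction follows from the equilibrium constant (K = 3.60 M⁻¹, k = 2.40 M⁻² s⁻¹)
    starting material + free catalyst → spent catalyst (k = 3.80 × 10⁻⁵ M⁻¹ s⁻¹)

**The quotient again.** South still held 87.4% of its free catalyst at 4.00 h. Its end amounts give a quotient of 2.06 M⁻¹, lower than the stall quotient, and south reached 44.2% at 40.0 h. For a second flask like south, dosed with 1.4 M partner, the stall quotient gives 78.9%, and that flask gave 76.9% at 4.00 h.

The numbers in the tables were computed on assumed constants; noise was put on by code.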